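A direct plan would build the central ring de novo: two aryloxyacetate units and a malonyl unit would be joined by Claisen condensation, acylation of a bis(silyl enol ether) and Dieckmann aromatisation to the benzoate A1.
Two of the three hydroxyls of A1 would then be methylated and the ester removed by saponification and decarboxylation, leaving the monophenol A2.
A2 would be joined to the iodide A3 by an Ullmann coupling to give the undecamethyl ether A4, and all methyl ethers would be cleaved at the end.
Weak points: (a) the ring construction: six enolate operations through labile β-keto ester and silyl dienol ether intermediates, only to make one benzene ring;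
(b) the partial methylation: it must stop at two of three hydroxyls, held only by a hydrogen bond and by stoichiometry, and is followed by a decarboxylation that builds nothing;
(c) the late Ullmann coupling: a very electron-rich iodide with two ortho methoxy groups must meet an ortho-substituted phenol when all advanced material is at stake.

**Retrosynthetic overview**
Ring B (central) is numbered B1 = C–H, B2 = C–O–ring A (2,4,6-trihydroxyphenyl), B3 and B5 = C–O–rings D and C (both 3,4,5-trihydroxyphenyl), B4 and B6 = C–OH. B4 and B6 stand ortho or para to both B3 and B5, so they are carried as formyl groups that doubly activate fluorides at B3 and B5 and are afterwards oxidised to those hydroxyls.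
Key disconnection: the B3–O and B5–O bonds are cut together, giving the 2,4-difluoroisophthalaldehyde 9 and two molecules of 3,4,5-trimethoxyphenol; rings C and D are identical, so no regiochemical question arises.
9 comes from the bromodifluoro diaryl ether 6 by a position-defined double formylation (C–Br and the C–H between the fluorines); 6 comes from a purchased aryl iodide and 2,4,6-trimethoxyphenol through a diaryliodonium salt, so the B2–O bond is made at the unhindered, electron-poor ring B carbon.
No ring is built (ring B is bought), no hydroxyl is differentiated by partial protection (the two free hydroxyls arise from formyl groups), and no coupling of two hindered partners occurs late. The target is achiral.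

Key step: step 4

Assumption: compounds 1 and 5 are taken as purchasable building blocks.

Step 1
Reactants: 1 1-bromo-2,4-difluoro-5-iodobenzene; 2 1,3,5-trimethoxybenzene
Product: 4 (5-bromo-2,4-difluorophenyl)(2,4,6-trimethoxyphenyl)iodonium 4-methylbenzenesulfonate, via 1-bromo-2,4-difluoro-5-[hydroxy(tosyloxy)iodo]benzene 3 (not isolated)
Conditions: mCPBA (1.1 equiv), TsOH·H2O (1.05 equiv), MeCN, 60 °C, 1 h; then 2 (1.05 equiv), 60 °C → rt; precipitation with Et2O
Reagents that add atoms: 4-methylbenzenesulfonic acid monohydrate, Cc1ccc(cc1)S(O)(=O)=O.O; 3-chloroperbenzoic acid, O=C(OO)c1cccc(Cl)c1 (O in 3 only)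
Why: One-pot diaryliodonium salt synthesis, in which the aryl iodide is oxidised to a trivalent [hydroxy(tosyloxy)iodo]arene that is then attacked by the very nucleophilic 1,3,5-trimethoxybenzene (electrophilic aromatic substitution), the trimethoxyphenyl group serving as the ligand that is not transferred later.

Step 2
Reactants: 4 (5-bromo-2,4-difluorophenyl)(2,4,6-trimethoxyphenyl)iodonium 4-methylbenzenesulfonate; 5 2,4,6-trimethoxyphenol
Product: 6 2-(5-bromo-2,4-difluorophenoxy)-1,3,5-trimethoxybenzene
Conditions: 5 (1.1 equiv), KOt-Bu (1.1 equiv), THF, 0 °C, 15 min; then 4, 0 → 40 °C, Ar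
Reagents that add atoms: none
Why: Metal-free O-arylation of a phenoxide with a diaryliodonium salt (ligand exchange at trivalent iodine, then ligand coupling), a reaction type that tolerates two ortho substituents on the phenoxide and transfers the electron-poor, ortho-fluorinated aryl group instead of the trimethoxyphenyl group.

Step 3
Reactants: 6 2-(5-bromo-2,4-difluorophenoxy)-1,3,5-trimethoxybenzene
Product: 9 2,4-difluoro-5-(2,4,6-trimethoxyphenoxy)benzene-1,3-dicarbaldehyde, via lithium [2,4-difluoro-5-(2,4,6-trimethoxyphenoxy)phenyl](dimethylamino)methanolate 7 (not isolated), via dilithium [2,4-difluoro-5-(2,4,6-trimethoxyphenoxy)-1,3-phenylene]bis[(dimethylamino)methanolate] 8 (not isolated)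
Conditions: n-BuLi (1.05 equiv), THF, −78 °C, 20 min; DMF (1.1 equiv); LiN(i-Pr)2 (commercial solution, 1.3 equiv), −78 °C, 1 h; DMF (1.5 equiv); 1 M HCl, −78 °C → rt
Reagents that add atoms: N,N-dimethylformamide, CN(C)C=O; n-butyllithium, [Li]CCCC (Li in 7 and 8 only); lithium diisopropylamide, CC(C)[N-]C(C)C.[Li+] (Li in 8 only)
Why: Bromine–lithium exchange and formylation, followed, with the first formyl group masked in the flask as its lithium hemiaminolate, by directed ortho-lithiation of the C–H flanked by both fluorines (the most acidic position) and a second formylation, so that both formyl positions are fixed by the bromine and the two fluorines.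

Step 4
Reactants: 9 2,4-difluoro-5-(2,4,6-trimethoxyphenoxy)benzene-1,3-dicarbaldehyde; 10 3,4,5-trimethoxyphenol
Product: 12 5-(2,4,6-trimethoxyphenoxy)-2,4-bis(3,4,5-trimethoxyphenoxy)benzene-1,3-dicarbaldehyde, via 4-fluoro-5-(2,4,6-trimethoxyphenoxy)-2-(3,4,5-trimethoxyphenoxy)benzene-1,3-dicarbaldehyde 11 (not isolated)
Conditions: 10 (2.3 equiv), K2CO3 (3 equiv), DMF, 25 → 60 °C, Ar
Reagents that add atoms: none
Why: Twofold nucleophilic aromatic substitution by addition–elimination: potassium 3,4,5-trimethoxyphenoxide adds to each fluorine-bearing carbon to give an anionic σ-adduct whose charge is taken up by both formyl groups (the fluoride between them has two ortho formyl groups, the other has one ortho and one para), and fluoride is lost. The closest known reaction type is the diaryl ether synthesis from ortho- or para-fluorobenzaldehydes and phenoxides, run here twice on one ring so that three components are joined and the two most hindered ether bonds of the target, at B3 and B5 on either side of the B4 oxygen, are made in one operation. No ring is closed and no stereocentre is formed. The only selectivity needed is that substitution occurs at the two C–F carbons and through oxygen: both sites take the same nucleophile, so the order of the two substitutions (11 is drawn for one of the two possible orders) does not matter, and the aryloxy group that enters first stands meta to the remaining fluoride and does not deactivate it. The ring A ether at B2 is meta to both formyl groups and is not displaced, and addition of phenoxide to the aldehydes is reversible, so they survive.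

Step 5
Reactants: 12 5-(2,4,6-trimethoxyphenoxy)-2,4-bis(3,4,5-trimethoxyphenoxy)benzene-1,3-dicarbaldehyde
Product: 14 5-(2,4,6-trimethoxyphenoxy)-2,4-bis(3,4,5-trimethoxyphenoxy)benzene-1,3-diol, via 5-(2,4,6-trimethoxyphenoxy)-2,4-bis(3,4,5-trimethoxyphenoxy)-1,3-phenylene diformate 13 (not isolated)
Conditions: mCPBA (3 equiv), CH2Cl2, 0 °C → rt; aqueous work-up; then MeOH, Et3N (cat.), rt, Ar
Reagents that add atoms: 3-chloroperbenzoic acid, O=C(OO)c1cccc(Cl)c1
Why: Double Baeyer–Villiger (Dakin-type) oxidation, in which each formyl-bearing carbon has aryloxy donors ortho and para or at both ortho positions so that the aryl group migrates in the peracid adduct, followed by methanolysis of the two aryl formates to the ring B hydroxyls at B4 and B6.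

Step 6
Reactants: 14 5-(2,4,6-trimethoxyphenoxy)-2,4-bis(3,4,5-trimethoxyphenoxy)benzene-1,3-diol
Product: 15 2-[3,5-dihydroxy-2,4-bis(3,4,5-trihydroxyphenoxy)phenoxy]benzene-1,3,5-triol (target, achiral)
Conditions: BBr3 (20 equiv), CH2Cl2, −78 °C → rt, Ar; MeOH then H2O, 0 °C; EtOAc extraction; Sephadex LH-20 (degassed MeOH)
Reagents that add atoms: none
Why: Lewis-acid ether cleavage, in which bromide attacks the methyl carbon (SN2) of each of the nine boron-complexed aryl methyl ethers, while the three diaryl ether links offer no sp3 carbon and should stay intact.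

**Compound list**
1 | 1-bromo-2,4-difluoro-5-iodobenzene | Fc1cc(F)c(I)cc1Br | starting material
2 | 1,3,5-trimethoxybenzene | COc1cc(OC)cc(OC)c1 | starting material
3 | 1-bromo-2,4-difluoro-5-[hydroxy(tosyloxy)iodo]benzene (not isolated) | Cc1ccc(cc1)S(=O)(=O)OI(O)c1cc(Br)c(F)cc1F | intermediate
4 | (5-bromo-2,4-difluorophenyl)(2,4,6-trimethoxyphenyl)iodonium 4-methylbenzenesulfonate | COc1cc(OC)c([I+]c2cc(Br)c(F)cc2F)c(OC)c1.Cc1ccc(cc1)S([O-])(=O)=O | intermediate
5 | 2,4,6-trimethoxyphenol | COc1cc(OC)c(O)c(OC)c1 | starting material
6 | 2-(5-bromo-2,4-difluorophenoxy)-1,3,5-trimethoxybenzene | COc1cc(OC)c(Oc2cc(Br)c(F)cc2F)c(OC)c1 | intermediate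
7 | lithium [2,4-difluoro-5-(2,4,6-trimethoxyphenoxy)phenyl](dimethylamino)methanolate (not isolated) | [Li+].COc1cc(OC)c(Oc2cc(C([O-])N(C)C)c(F)cc2F)c(OC)c1 | intermediate
8 | dilithium [2,4-difluoro-5-(2,4,6-trimethoxyphenoxy)-1,3-phenylene]bis[(dimethylamino)methanolate] (not isolated) | [Li+].[Li+].COc1cc(OC)c(Oc2cc(C([O-])N(C)C)c(F)c(C([O-])N(C)C)c2F)c(OC)c1 | intermediate
9 | 2,4-difluoro-5-(2,4,6-trimethoxyphenoxy)benzene-1,3-dicarbaldehyde | COc1cc(OC)c(Oc2cc(C=O)c(F)c(C=O)c2F)c(OC)c1 | intermediate
10 | 3,4,5-trimethoxyphenol | COc1cc(O)cc(OC)c1OC | starting material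
11 | 4-fluoro-5-(2,4,6-trimethoxyphenoxy)-2-(3,4,5-trimethoxyphenoxy)benzene-1,3-dicarbaldehyde (not isolated) | COc1cc(OC)c(Oc2cc(C=O)c(Oc3cc(OC)c(OC)c(OC)c3)c(C=O)c2F)c(OC)c1 | intermediate
12 | 5-(2,4,6-trimethoxyphenoxy)-2,4-bis(3,4,5-trimethoxyphenoxy)benzene-1,3-dicarbaldehyde | COc1cc(OC)c(Oc2cc(C=O)c(Oc3cc(OC)c(OC)c(OC)c3)c(C=O)c2Oc2cc(OC)c(OC)c(OC)c2)c(OC)c1 | intermediate
13 | 5-(2,4,6-trimethoxyphenoxy)-2,4-bis(3,4,5-trimethoxyphenoxy)-1,3-phenylene diformate (not isolated) | COc1cc(OC)c(Oc2cc(OC=O)c(Oc3cc(OC)c(OC)c(OC)c3)c(OC=O)c2Oc2cc(OC)c(OC)c(OC)c2)c(OC)c1 | intermediate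
14 | 5-(2,4,6-trimethoxyphenoxy)-2,4-bis(3,4,5-trimethoxyphenoxy)benzene-1,3-diol | COc1cc(OC)c(Oc2cc(O)c(Oc3cc(OC)c(OC)c(OC)c3)c(O)c2Oc2cc(OC)c(OC)c(OC)c2)c(OC)c1 | intermediate
15 | 2-[3,5-dihydroxy-2,4-bis(3,4,5-trihydroxyphenoxy)phenoxy]benzene-1,3,5-triol | Oc1cc(O)c(Oc2cc(O)c(Oc3cc(O)c(O)c(O)c3)c(O)c2Oc2cc(O)c(O)c(O)c2)c(O)c1 | target

Total step count: 6. Longest linear sequence: 6 steps (from 1 to 15).

**Steps most likely to fail**

Step 3 may fail through loss of lithium fluoride from the aryllithium that sits between the two fluorines (aryne formation), or through incomplete second metalation while the first hemiaminolate is present. The fallback sets out from 6 and separates the two formylations by mechanism. Deprotonation between the fluorines with LiN(i-Pr)2 and quenching with DMF would give 3-bromo-2,6-difluoro-5-(2,4,6-trimethoxyphenoxy)benzaldehyde F1. Its C–Br bond would then be converted into the second formyl group by palladium-catalysed reductive carbonylation (PdCl2(PPh3)2, CO, HCO2Na, DMF, 100 °C), returning to the route at 9.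

Step 5 may fail through acid-promoted attack of an electron-rich trimethoxyphenoxy ring on the neighbouring formyl group (xanthene-type ring closure), or through hydrogen instead of aryl migration at the first formyl group while the second still withdraws electrons. The fallback sets out from 6 and replaces the latent hydroxyl by an acetyl group, which has no migrating hydrogen and is a much weaker electrophile. The metalation sequence of step 3 with N-methoxy-N-methylacetamide in place of DMF would give 1,1'-[2,4-difluoro-5-(2,4,6-trimethoxyphenoxy)-1,3-phenylene]di(ethan-1-one) F2. Double substitution with 10 and K2CO3 would give 1,1'-[5-(2,4,6-trimethoxyphenoxy)-2,4-bis(3,4,5-trimethoxyphenoxy)-1,3-phenylene]di(ethan-1-one) F3. Baeyer–Villiger oxidation with mCPBA would give 5-(2,4,6-trimethoxyphenoxy)-2,4-bis(3,4,5-trimethoxyphenoxy)-1,3-phenylene diacetate F4, and methanolysis (MeOH, cat. K2CO3) would return to the route at 14.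

Step 2 may fail through electron transfer from the very electron-rich phenoxide to the iodonium salt, or through base-induced aryne formation next to the iodonium group, both of which consume the salt without forming the ether. The fallback sets out from 1 and 5 and joins them directly by a copper-catalysed Ullmann coupling (CuI, picolinic acid, K3PO4, DMSO, 80 °C). Here the electrophile is an electron-poor iodide with only one small ortho substituent, and the C–I bond should react before the C–Br bond. It returns to the route at 6, and no new compound arises on the way (F0).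

**Further compounds**
F1 | step 3 | 3-bromo-2,6-difluoro-5-(2,4,6-trimethoxyphenoxy)benzaldehyde | COc1cc(OC)c(Oc2cc(Br)c(F)c(C=O)c2F)c(OC)c1
F2 | step 5 | 1,1'-[2,4-difluoro-5-(2,4,6-trimethoxyphenoxy)-1,3-phenylene]di(ethan-1-one) | COc1cc(OC)c(Oc2cc(C(C)=O)c(F)c(C(C)=O)c2F)c(OC)c1
F3 | step 5 | 1,1'-[5-(2,4,6-trimethoxyphenoxy)-2,4-bis(3,4,5-trimethoxyphenoxy)-1,3-phenylene]di(ethan-1-one) | COc1cc(OC)c(Oc2cc(C(C)=O)c(Oc3cc(OC)c(OC)c(OC)c3)c(C(C)=O)c2Oc2cc(OC)c(OC)c(OC)c2)c(OC)c1
F4 | step 5 | 5-(2,4,6-trimethoxyphenoxy)-2,4-bis(3,4,5-trimethoxyphenoxy)-1,3-phenylene diacetate | COc1cc(OC)c(Oc2cc(OC(C)=O)c(Oc3cc(OC)c(OC)c(OC)c3)c(OC(C)=O)c2Oc2cc(OC)c(OC)c(OC)c2)c(OC)c1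
F0 | step 2 | none | none
A1 | direct plan | methyl 2,4,6-trihydroxy-3,5-bis(3,4,5-trimethoxyphenoxy)benzoate | COC(=O)c1c(O)c(Oc2cc(OC)c(OC)c(OC)c2)c(O)c(Oc3cc(OC)c(OC)c(OC)c3)c1O
A2 | direct plan | 3,5-dimethoxy-2,4-bis(3,4,5-trimethoxyphenoxy)phenol | Oc1cc(OC)c(Oc2cc(OC)c(OC)c(OC)c2)c(OC)c1Oc3cc(OC)c(OC)c(OC)c3
A3 | direct plan | 2-iodo-1,3,5-trimethoxybenzene | COc1cc(OC)c(I)c(OC)c1
A4 | direct plan | 1,3-dimethoxy-5-(2,4,6-trimethoxyphenoxy)-2,4-bis(3,4,5-trimethoxyphenoxy)benzene | COc1cc(OC)c(Oc2cc(OC)c(Oc3cc(OC)c(OC)c(OC)c3)c(OC)c2Oc4cc(OC)c(OC)c(OC)c4)c(OC)c1
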